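**Plan**

- Ring A is the prenylated ring, numbered C1 (prenyl), C2 (OH), C3 (H), C4 (OH), C5 (CHO), C6 (aroyl); ring B is the brominated ring.
- Retrosynthesis: the four phenols come from MOM ethers and the diaryl ketone from a 2,2-diaryl-1,3-dithiane; then the ring A C6–C(ketone) bond and the ring A C5–CHO bond are cut together; last, the prenyl–C1 bond of the ring A bromide is cut.
- Enabling feature: the aroyl carbon C6 and the formyl carbon C5 of ring A are neighbours, and C5 lies next to the oxygen-bearing C4. A C5≡C6 aryne polarised by the C4 oxygen therefore takes the ring B acyl-anion equivalent at C6 and leaves an aryllithium at C5 for formylation.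
- Forward: ring A bromide 6 from 5-bromoresorcinol (MOM, iodination, iodine–magnesium exchange and prenylation); ring B dithiane 10 from atranol (bromination, dithioacetal, MOM); 6, 10 and DMF are joined in one three-component aryne coupling; dithiane hydrolysis and MOM removal finish the route.
- Both benzene rings are bought, none is built. The target has no stereocentre and no stereogenic double bond, so no stereochemistry has to be set.

Key step: step 7

Assumption: 2,6-dihydroxy-4-methylbenzaldehyde (atranol) is bought, and LiTMP (lithium 2,2,6,6-tetramethylpiperidide) and i-PrMgCl·LiCl are used as preformed solutions.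

**Route**

Step 1
Reactants: 1 5-bromobenzene-1,3-diol
Product: 2 1-bromo-3,5-bis(methoxymethoxy)benzene
Conditions: NaH, MOMCl, DMF, 0 °C → rt
Reagents that add atoms: chloromethyl methyl ether (MOMCl) COCCl
Why: Double Williamson O-alkylation of the sodium phenoxides with the reactive chloromethyl ether gives the bis-MOM ether, whose oxygen atoms later polarise the aryne and which is removable with mild acid.

Step 2
Reactants: 2 1-bromo-3,5-bis(methoxymethoxy)benzene
Product: 3 1-bromo-2-iodo-3,5-bis(methoxymethoxy)benzene
Conditions: NIS, DMF, rt, dark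
Reagents that add atoms: N-iodosuccinimide O=C1CCC(=O)N1I
Why: Electrophilic aromatic iodination should go to the position para to one MOM-oxy group and ortho to the other (next to bromine) rather than to the shielded position between the two MOM-oxy groups, as in formylation and halogenation of 5-substituted resorcinol diethers.

Step 3
Reactants: 3 1-bromo-2-iodo-3,5-bis(methoxymethoxy)benzene; 4 1-bromo-3-methylbut-2-ene (prenyl bromide)
Product: 6 1-bromo-3,5-bis(methoxymethoxy)-2-(3-methylbut-2-en-1-yl)benzene, via arylmagnesium chloride 5 (not isolated)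
Conditions: i-PrMgCl·LiCl, THF, −40 °C; CuBr·SMe2 (10 mol %), 4, −40 → 0 °C
Reagents that add atoms: none
Why: Iodine–magnesium exchange is much faster than bromine–magnesium exchange and the ortho-bromoaryl Grignard reagent 5 should not lose MgBrCl at low temperature, so copper-catalysed allylic substitution at the primary carbon of prenyl bromide places the prenyl group between bromine and MOM-oxy.

Step 4
Reactants: 7 2,6-dihydroxy-4-methylbenzaldehyde (atranol)
Product: 8 3-bromo-2,6-dihydroxy-4-methylbenzaldehyde
Conditions: NBS (1.0 equiv), MeCN, −20 → 0 °C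
Reagents that add atoms: N-bromosuccinimide O=C1CCC(=O)N1Br
Why: Electrophilic aromatic bromination of the symmetrical, doubly activated ring with one equivalent of NBS at low temperature should stop at the monobromide, the two free positions being equivalent.

Step 5
Reactants: 8 3-bromo-2,6-dihydroxy-4-methylbenzaldehyde
Product: 9 2-(3-bromo-2,6-dihydroxy-4-methylphenyl)-1,3-dithiane
Conditions: HS(CH2)3SH, BF3·OEt2, CH2Cl2, 0 °C → rt
Reagents that add atoms: propane-1,3-dithiol SCCCS
Why: Lewis acid catalysed dithioacetalisation turns the aldehyde into the 1,3-dithiane needed as acyl-anion equivalent (Corey–Seebach umpolung), and it is run on the free phenols because MOM ethers would not survive BF3 and a thiol.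

Step 6
Reactants: 9 2-(3-bromo-2,6-dihydroxy-4-methylphenyl)-1,3-dithiane
Product: 10 2-[3-bromo-2,6-bis(methoxymethoxy)-4-methylphenyl]-1,3-dithiane
Conditions: NaH, MOMCl, DMF, 0 °C → rt
Reagents that add atoms: chloromethyl methyl ether (MOMCl) COCCl
Why: Williamson O-alkylation of the two phenoxides with MOMCl should be clean because the dithiane C–H is far too weakly acidic for NaH and the sulfide sulfur is a poor nucleophile.

Step 7
Reactants: 10 2-[3-bromo-2,6-bis(methoxymethoxy)-4-methylphenyl]-1,3-dithiane; 6 1-bromo-3,5-bis(methoxymethoxy)-2-(3-methylbut-2-en-1-yl)benzene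
Product: 16 2-{2-[3-bromo-2,6-bis(methoxymethoxy)-4-methylphenyl]-1,3-dithian-2-yl}-4,6-bis(methoxymethoxy)-3-(3-methylbut-2-en-1-yl)benzaldehyde, via lithiated dithiane 11 (not isolated), via lithiated bromoarene 12 (not isolated), via aryne 13 (not isolated), via aryllithium 14 (not isolated), via lithium hemiaminolate 15 (not isolated)
Conditions: 10, LiTMP, THF, −40 °C; add to 6 + LiTMP, THF, −78 °C; −78 → −20 °C; DMF, −78 °C → rt; H2O
Reagents that add atoms: N,N-dimethylformamide CN(C)C=O
Why: LiTMP removes the dithiane C–H of 10 (giving 11) and, in a separate flask, the ring A hydrogen of 6 that lies between the bromine-bearing and a MOM-oxy-bearing carbon (giving 12); on warming 12 loses LiBr to give aryne 13, carbanion 11 adds to it to form the ring A–C(dithiane) bond and aryllithium 14, and DMF formylates 14 through hemiaminolate 15. The closest known reaction type is the three-component aryne coupling in which a carbon nucleophile (an organolithium, a Grignard reagent or a stabilised carbanion) adds to an aryne made from a haloarene and the new aryl metal is trapped by an electrophile such as DMF. No ring is closed and no stereocentre is formed. The step needs regioselective addition across the aryne: the MOM-oxy group on C4, beside the C5 terminus, withdraws electron density through the sigma frame, so the nucleophile attacks the distal terminus C6 and the charge develops at C5, where it is stabilised inductively and by Li–O chelation, while the prenyl group beside C6 opposes this only sterically. It also needs site-selective metalation of 6, expected because the C5 hydrogen (flanked by bromine and MOM-oxy) is the most acidic toward the amide base and only its removal leads on irreversibly to the aryne, and it needs ring B to stay intact, which holds because its bromine has no ortho hydrogen and cannot give a second aryne. The carbon–carbon bond is made while the neighbouring C5 carries only lithium, so the most congested bond of the target forms before the second ortho substituent is in place.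

Step 8
Reactants: 16 2-{2-[3-bromo-2,6-bis(methoxymethoxy)-4-methylphenyl]-1,3-dithian-2-yl}-4,6-bis(methoxymethoxy)-3-(3-methylbut-2-en-1-yl)benzaldehyde
Product: 17 2-[3-bromo-2,6-bis(methoxymethoxy)-4-methylbenzoyl]-4,6-bis(methoxymethoxy)-3-(3-methylbut-2-en-1-yl)benzaldehyde
Conditions: PhI(OCOCF3)2, NaHCO3, MeCN/H2O (9:1), 0 °C
Reagents that add atoms: water O
Why: Oxidative dithiane hydrolysis by the hypervalent iodine reagent (sulfur oxidation, ionisation to the doubly benzylic thionium ion, capture by water) is fast for diaryl dithianes and relieves strain at the congested carbon, and the buffered medium should spare the prenyl double bond, the aldehyde and the MOM ethers.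

Step 9
Reactants: 17 2-[3-bromo-2,6-bis(methoxymethoxy)-4-methylbenzoyl]-4,6-bis(methoxymethoxy)-3-(3-methylbut-2-en-1-yl)benzaldehyde
Product: 18 2-(3-bromo-2,6-dihydroxy-4-methylbenzoyl)-4,6-dihydroxy-3-(3-methylbut-2-en-1-yl)benzaldehyde (Pestalone C)
Conditions: 3 M aq. HCl, THF/i-PrOH, 40 °C
Reagents that add atoms: none
Why: Acid-catalysed acetal hydrolysis removes all four MOM groups as formaldehyde and methanol under conditions routinely used on ortho-prenyl phenols, and should give the target.

**Compound list**

1 | 5-bromobenzene-1,3-diol (5-bromoresorcinol) | Oc1cc(O)cc(Br)c1 | starting material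
2 | 1-bromo-3,5-bis(methoxymethoxy)benzene | COCOc1cc(Br)cc(OCOC)c1 | intermediate
3 | 1-bromo-2-iodo-3,5-bis(methoxymethoxy)benzene | COCOc1cc(Br)c(I)c(OCOC)c1 | intermediate
4 | 1-bromo-3-methylbut-2-ene (prenyl bromide) | CC(C)=CCBr | starting material
5 | [2-bromo-4,6-bis(methoxymethoxy)phenyl]magnesium chloride (not isolated) | COCOc1cc(Br)c([Mg]Cl)c(OCOC)c1 | intermediate
6 | 1-bromo-3,5-bis(methoxymethoxy)-2-(3-methylbut-2-en-1-yl)benzene | CC(C)=CCc1c(Br)cc(OCOC)cc1OCOC | intermediate
7 | 2,6-dihydroxy-4-methylbenzaldehyde (atranol) | Cc1cc(O)c(C=O)c(O)c1 | starting material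
8 | 3-bromo-2,6-dihydroxy-4-methylbenzaldehyde | Cc1cc(O)c(C=O)c(O)c1Br | intermediate
9 | 2-(3-bromo-2,6-dihydroxy-4-methylphenyl)-1,3-dithiane | Cc1cc(O)c(C2SCCCS2)c(O)c1Br | intermediate
10 | 2-[3-bromo-2,6-bis(methoxymethoxy)-4-methylphenyl]-1,3-dithiane | COCOc1cc(C)c(Br)c(OCOC)c1C1SCCCS1 | intermediate
11 | {2-[3-bromo-2,6-bis(methoxymethoxy)-4-methylphenyl]-1,3-dithian-2-yl}lithium (not isolated) | [Li]C1(SCCCS1)c1c(OCOC)cc(C)c(Br)c1OCOC | intermediate
12 | [2-bromo-4,6-bis(methoxymethoxy)-3-(3-methylbut-2-en-1-yl)phenyl]lithium (not isolated) | [Li]c1c(Br)c(CC=C(C)C)c(OCOC)cc1OCOC | intermediate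
13 | 3,5-bis(methoxymethoxy)-6-(3-methylbut-2-en-1-yl)benzyne (1,2-didehydrobenzene; not isolated) | CC(C)=CCC1=C(OCOC)C=C(OCOC)C#C1 | intermediate
14 | (2-{2-[3-bromo-2,6-bis(methoxymethoxy)-4-methylphenyl]-1,3-dithian-2-yl}-4,6-bis(methoxymethoxy)-3-(3-methylbut-2-en-1-yl)phenyl)lithium (not isolated) | [Li]c1c(OCOC)cc(OCOC)c(CC=C(C)C)c1C1(SCCCS1)c1c(OCOC)cc(C)c(Br)c1OCOC | intermediate
15 | lithium (dimethylamino)(2-{2-[3-bromo-2,6-bis(methoxymethoxy)-4-methylphenyl]-1,3-dithian-2-yl}-4,6-bis(methoxymethoxy)-3-(3-methylbut-2-en-1-yl)phenyl)methanolate (racemic; not isolated) | [Li]OC(N(C)C)c1c(OCOC)cc(OCOC)c(CC=C(C)C)c1C1(SCCCS1)c1c(OCOC)cc(C)c(Br)c1OCOC | intermediate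
16 | 2-{2-[3-bromo-2,6-bis(methoxymethoxy)-4-methylphenyl]-1,3-dithian-2-yl}-4,6-bis(methoxymethoxy)-3-(3-methylbut-2-en-1-yl)benzaldehyde | CC(C)=CCc1c(OCOC)cc(OCOC)c(C=O)c1C1(SCCCS1)c1c(OCOC)cc(C)c(Br)c1OCOC | intermediate
17 | 2-[3-bromo-2,6-bis(methoxymethoxy)-4-methylbenzoyl]-4,6-bis(methoxymethoxy)-3-(3-methylbut-2-en-1-yl)benzaldehyde | CC(C)=CCc1c(OCOC)cc(OCOC)c(C=O)c1C(=O)c1c(OCOC)cc(C)c(Br)c1OCOC | intermediate
18 | 2-(3-bromo-2,6-dihydroxy-4-methylbenzoyl)-4,6-dihydroxy-3-(3-methylbut-2-en-1-yl)benzaldehyde (Pestalone C) | CC(C)=CCc1c(O)cc(O)c(C=O)c1C(=O)c1c(O)cc(C)c(Br)c1O | target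

**Count**

Total steps: 9. Longest linear sequence: 6 steps (steps 1, 2, 3, 7, 8, 9 or steps 4, 5, 6, 7, 8, 9).

**Steps most likely to fail**

Step 7. The bulky tertiary dithiane carbanion may add too slowly to the aryne terminus beside the prenyl group, so that the aryne is consumed by amide addition or oligomerisation; metalation of 6 between the two MOM-oxy groups may also compete. The fallback uses aryllithium addition to an aldehyde followed by oxidation, with the formyl carbon placed on ring A first. It sets out from 6 and 8 and comes back at 18. Compound 6 is lithiated with LiTMP at −78 °C and aryllithium 12 is trapped with DMF at that temperature, before LiBr is lost, to give 2-bromo-4,6-bis(methoxymethoxy)-3-(3-methylbut-2-en-1-yl)benzaldehyde F1. HC(OMe)3 and catalytic PPTS in MeOH at rt convert F1 into 1-bromo-2-(dimethoxymethyl)-3,5-bis(methoxymethoxy)-6-(3-methylbut-2-en-1-yl)benzene F2. Compound 8 is protected with NaH and MOMCl to give 3-bromo-2,6-bis(methoxymethoxy)-4-methylbenzaldehyde F3. Bromine–lithium exchange on F2 (n-BuLi, THF, −78 °C) and addition to F3 should give the racemic benzhydrol [3-bromo-2,6-bis(methoxymethoxy)-4-methylphenyl][2-(dimethoxymethyl)-3,5-bis(methoxymethoxy)-6-(3-methylbut-2-en-1-yl)phenyl]methanol F4. Dess–Martin periodinane oxidises it to [3-bromo-2,6-bis(methoxymethoxy)-4-methylphenyl][2-(dimethoxymethyl)-3,5-bis(methoxymethoxy)-6-(3-methylbut-2-en-1-yl)phenyl]methanone F5. The aqueous HCl conditions of step 9 then remove the dimethyl acetal and the four MOM groups to give 18.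

Step 8. Oxidation of the prenyl double bond or of the electron-rich rings by the iodine reagent may compete with sulfur oxidation, or capture of water at the congested carbon may be slow. The fallback is a two-stage, sulfoxide-mediated hydrolysis merged with the deprotection. It sets out from 16 and comes back at 18. NaIO4 (1 equiv, MeOH/H2O, 0 °C), which oxidises sulfides much faster than alkenes, should give 2-{2-[3-bromo-2,6-bis(methoxymethoxy)-4-methylphenyl]-1-oxido-1,3-dithian-2-yl}-4,6-bis(methoxymethoxy)-3-(3-methylbut-2-en-1-yl)benzaldehyde F6 as a mixture of stereoisomers. The aqueous HCl of step 9 then hydrolyses the monosulfoxide, which ionises far more easily than the sulfide, together with the four MOM ethers, and gives 18 directly.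

Step 9. Acid may promote cyclisation of the prenyl group onto the neighbouring ring A phenol (chroman formation), or ring closure between the formyl group and the neighbouring ketone or a ring B phenol. The fallback transfers the MOM groups to silicon under non-protic conditions. It sets out from 17 and comes back at 18. TMSOTf and 2,2'-bipyridyl in CH2Cl2 at 0 °C convert aromatic MOM ethers through pyridinium intermediates into aryl silyl ethers, here 2-{3-bromo-4-methyl-2,6-bis[(trimethylsilyl)oxy]benzoyl}-3-(3-methylbut-2-en-1-yl)-4,6-bis[(trimethylsilyl)oxy]benzaldehyde F7. Water at neutral pH during work-up hydrolyses F7 to 18.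

**Further compounds**

F1 | step 7 | 2-bromo-4,6-bis(methoxymethoxy)-3-(3-methylbut-2-en-1-yl)benzaldehyde | CC(C)=CCc1c(OCOC)cc(OCOC)c(C=O)c1Br
F2 | step 7 | 1-bromo-2-(dimethoxymethyl)-3,5-bis(methoxymethoxy)-6-(3-methylbut-2-en-1-yl)benzene | CC(C)=CCc1c(OCOC)cc(OCOC)c(C(OC)OC)c1Br
F3 | step 7 | 3-bromo-2,6-bis(methoxymethoxy)-4-methylbenzaldehyde | COCOc1cc(C)c(Br)c(OCOC)c1C=O
F4 | step 7 | [3-bromo-2,6-bis(methoxymethoxy)-4-methylphenyl][2-(dimethoxymethyl)-3,5-bis(methoxymethoxy)-6-(3-methylbut-2-en-1-yl)phenyl]methanol (racemic) | CC(C)=CCc1c(OCOC)cc(OCOC)c(C(OC)OC)c1C(O)c1c(OCOC)cc(C)c(Br)c1OCOC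
F5 | step 7 | [3-bromo-2,6-bis(methoxymethoxy)-4-methylphenyl][2-(dimethoxymethyl)-3,5-bis(methoxymethoxy)-6-(3-methylbut-2-en-1-yl)phenyl]methanone | CC(C)=CCc1c(OCOC)cc(OCOC)c(C(OC)OC)c1C(=O)c1c(OCOC)cc(C)c(Br)c1OCOC
F6 | step 8 | 2-{2-[3-bromo-2,6-bis(methoxymethoxy)-4-methylphenyl]-1-oxido-1,3-dithian-2-yl}-4,6-bis(methoxymethoxy)-3-(3-methylbut-2-en-1-yl)benzaldehyde (mixture of stereoisomers) | CC(C)=CCc1c(OCOC)cc(OCOC)c(C=O)c1C1(SCCCS1=O)c1c(OCOC)cc(C)c(Br)c1OCOC
F7 | step 9 | 2-{3-bromo-4-methyl-2,6-bis[(trimethylsilyl)oxy]benzoyl}-3-(3-methylbut-2-en-1-yl)-4,6-bis[(trimethylsilyl)oxy]benzaldehyde | CC(C)=CCc1c(O[Si](C)(C)C)cc(O[Si](C)(C)C)c(C=O)c1C(=O)c1c(O[Si](C)(C)C)cc(C)c(Br)c1O[Si](C)(C)C
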